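**Plan**

- Numbering (germacrane): ring C1–C10 with C1 ketone, C2–C3 epoxide, C4 (methyl C15), C5, C6 (lactone O), C7, C8 and C9 (crotonates), C10 (OH, methyl C14); C11(=C13) and the lactone carbonyl C12 sit on C7.
- Retrosynthesis first removes the hetero-bonds: the epoxide O, the C2=C3 unsaturation, the two crotonyl C–O bonds, the oxygens at C1/C10 (back to a C1=C10 alkene), the C4/C5 hydrogens (back to C4=C5) and the oxygens at C9, C8, C6 and C12. It then cuts the only ring C–C bond, C6–C7, which leaves farnesyl diphosphate.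
- Enabling feature: C1–C15 form one unbranched head-to-tail farnesyl chain, C6–C5–C4(C15)–C3–C2–C1–C10(C14)–C9–C8–C7–C11(C12)(C13). The ten-membered carbocycle is this chain closed between its head carbon C6 and C7.
- Forward order: farnesol → diphosphate → ten-membered ring (step 3) → γ-lactone ring by P450 oxidation at C12, C8 and C6 (steps 4–5) → C9 hydroxyl → 1,10-epoxide → saturation of C4=C5 → crotonates → ketol → enone → 2,3-epoxide.
- Stereochemistry: C7 from the cyclase; C6, C8 and C9 from P450 C–H hydroxylations; C10 from outer-face, hydroxyl-directed epoxidation of C1=C10 followed by inversion at C10 on hydrolysis; C4 from outer-face hydrogenation; C2/C3 from peroxide attack anti to the C4 methyl.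

Key step: step 3

Assumption: among the engineered CYP102A1 variants that hydroxylate germacranolides at the allylic C9 methylene, one that removes the 9α hydrogen of 10 is taken to be found by screening; the first fallback covers the 9β outcome.

**Route**

Step 1
Reactants: 1 (2E,6E)-farnesol
Product: 2 (2E,6E)-farnesyl chloride
Conditions: NCS, Me2S, CH2Cl2, −40 → 0 °C
Reagents that add atoms: N-chlorosuccinimide, O=C1CCC(=O)N1Cl
Why: Corey–Kim chlorination: the alcohol is activated as an alkoxysulfonium ion and displaced by chloride at the primary carbon (SN2), which should preserve both E alkenes without allylic transposition; no stereocentre is created.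

Step 2
Reactants: 2 (2E,6E)-farnesyl chloride
Product: 3 (2E,6E)-farnesyl diphosphate trisammonium salt
Conditions: (n-Bu4N)3HP2O7, MeCN, 25 °C; then Dowex 50W-X8 (NH4+ form), aq. NH4HCO3 (25 mM)/i-PrOH; cellulose chromatography
Reagents that add atoms: tris(tetrabutylammonium) hydrogen diphosphate, CCCC[N+](CCCC)(CCCC)CCCC.CCCC[N+](CCCC)(CCCC)CCCC.CCCC[N+](CCCC)(CCCC)CCCC.OP(=O)([O-])OP(=O)([O-])[O-]; ammonium hydrogencarbonate, [NH4+].OC(=O)[O-]
Why: SN2 displacement of the primary allylic chloride by the diphosphate anion in acetonitrile, the standard preparation of prenyl diphosphates, followed by cation exchange to the ammonium salt that is soluble in the enzyme buffer; no stereocentre is created.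

Step 3
Reactants: 3 (2E,6E)-farnesyl diphosphate trisammonium salt
Product: 4 (R)-germacrene A
Conditions: recombinant germacrene A synthase (His-tagged, from E. coli), MgCl2 (10 mM), HEPES pH 7.5, DTT, glycerol, pentane overlay, 30 °C; filtration through Et3N-deactivated alumina, storage at −20 °C
Reagents that add atoms: none
Why: Magnesium-assisted ionisation of the allylic diphosphate gives the C4–C5–C6 allyl cation (target numbering), which the enzyme holds folded so that the distal C7=C11 alkene attacks C6, forming the C6–C7 bond and the ten-membered ring, and the resulting tertiary C11 cation is quenched by loss of a proton to give the isopropenyl group. This is the natural reaction of a class 1 sesquiterpene synthase, the closest chemical analogue being a cation–alkene (Prins-type) macrocyclisation. The one ring closes in a 10-exo-trig sense with respect to the attacked C7=C11 bond, with Markovnikov bond formation at C7. The only new stereocentre, C7, is set as R by the active-site fold, which presents a single face of the C7=C11 alkene to C6. The step needs ten-membered rather than six- or eleven-membered closure, retention of both E alkenes and regioselective deprotonation at the terminal methyl, all of which are imposed by the enzyme pocket and its diphosphate–magnesium binding site and not by the substrate. The product is collected in the pentane layer and kept cold and free of acid, since it undergoes Cope rearrangement on heating and transannular cyclisation with acid.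

Step 4
Reactants: 4 (R)-germacrene A
Product: 7 germacrene A acid [(7R)-germacra-1(10)E,4E,11(13)-trien-12-oic acid], via germacratrien-12-ol 5 (not isolated), via germacratrien-12-al 6 (not isolated)
Conditions: yeast microsomes with germacrene A oxidase (CYP71AV-type) and cytochrome P450 reductase, NADP+ (cat.), glucose 6-phosphate, glucose-6-phosphate dehydrogenase, air, Tris-HCl pH 7.5, 30 °C; EtOAc extraction at pH 6, 4 °C
Reagents that add atoms: dioxygen, O=O
Why: Cytochrome P450 allylic oxidation by the pathway's own germacrene A oxidase, which takes the C12 methyl through alcohol and aldehyde to the acid in three oxygen-rebound cycles while leaving both ring alkenes and C7 untouched.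

Step 5
Reactants: 7 germacrene A acid
Product: 10 eupatolide (8β-hydroxygermacra-1(10)E,4E,11(13)-trien-12,6α-olide), via 8β-hydroxygermacrene A acid 8 (not isolated), via 6α,8β-dihydroxygermacrene A acid 9 (not isolated)
Conditions: yeast microsomes with sunflower CYP71BL1 (8β-hydroxylase), CYP71DD6 (eupatolide synthase) and cytochrome P450 reductase, NADP+ (cat.), glucose 6-phosphate, glucose-6-phosphate dehydrogenase, air, Tris-HCl pH 7.5, 30 °C
Reagents that add atoms: dioxygen, O=O
Why: Two regio- and stereospecific P450 C–H hydroxylations (hydrogen abstraction and oxygen rebound with retention) by the sunflower enzymes set the 8β- and 6α-oxygen centres, and the 6α-hydroxy acid closes spontaneously to the trans-fused α-methylene-γ-lactone, the 8β-hydroxyl being unable to reach C12 in a strain-free way.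

Step 6
Reactants: 10 eupatolide
Product: 11 9α-hydroxyeupatolide (8β,9α-dihydroxygermacra-1(10)E,4E,11(13)-trien-12,6α-olide)
Conditions: engineered CYP102A1 (P450 BM3) variant, NADP+ (cat.), glucose 6-phosphate, glucose-6-phosphate dehydrogenase, air, KPi pH 8.0, 2% DMSO, 25 °C
Reagents that add atoms: dioxygen, O=O
Why: Engineered CYP102A1 variants are known to hydroxylate the allylic C9 methylene of a germacranolide by hydrogen abstraction and oxygen rebound with retention, so a variant that abstracts the 9α hydrogen of 10 should give the 9α alcohol; the allylic activation by C1=C10 and the fused reductase domain make the reaction practical on this scaffold.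

Step 7
Reactants: 11 9α-hydroxyeupatolide
Product: 12 1β,10α-epoxy-8β,9α-dihydroxygermacra-4E,11(13)-dien-12,6α-olide
Conditions: VO(acac)2 (5 mol %), t-BuOOH (decane), CH2Cl2, 0 °C; Et3N-deactivated silica
Reagents that add atoms: tert-butyl hydroperoxide, CC(C)(C)OO
Why: Vanadium-catalysed hydroxyl-directed epoxidation: the allylic 9α-hydroxyl delivers the peroxide only to C1=C10, on the outer face of the E alkene whose C14 methyl lies on the β side, which is also the erythro mode preferred by an allylic alcohol with a geminal alkene substituent, so the 1β,10α-epoxide should form while C4=C5 and the conjugated methylene stay intact.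

Step 8
Reactants: 12 1β,10α-epoxy-8β,9α-dihydroxygermacra-4E,11(13)-dien-12,6α-olide
Product: 13 13-(dimethylamino)-1β,10α-epoxy-8β,9α-dihydroxy-11βH-germacr-4E-en-12,6α-olide
Conditions: Me2NH (2 M in THF), MeOH, 25 °C
Reagents that add atoms: dimethylamine, CNC
Why: Aza-Michael addition of the secondary amine to the α-methylene-γ-lactone, the usual reversible mask for this group; protonation of the enolate from the less hindered face gives a temporary C11 centre (11βH assumed) that is erased again in step 10.

Step 9
Reactants: 13 13-(dimethylamino)-1β,10α-epoxy-8β,9α-dihydroxy-11βH-germacr-4E-en-12,6α-olide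
Product: 14 13-(dimethylamino)-1β,10α-epoxy-8β,9α-dihydroxy-4αH,11βH-germacran-12,6α-olide
Conditions: H2 (1 atm), PtO2, EtOAc, 25 °C
Reagents that add atoms: none
Why: Heterogeneous catalytic syn-hydrogenation of the strained trisubstituted E alkene, now the only C=C bond in the molecule; hydrogen adds to the outer face of the alkene (C15 on the β side), that is to the α face of C4, which sets the 4β-methyl centre, while platinum in a neutral solvent should spare the epoxide and the allylic C6–O bond.

Step 10
Reactants: 14 13-(dimethylamino)-1β,10α-epoxy-8β,9α-dihydroxy-4αH,11βH-germacran-12,6α-olide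
Product: 16 1β,10α-epoxy-8β,9α-dihydroxy-4αH-germacr-11(13)-en-12,6α-olide, via trimethylammonium iodide 15 (not isolated)
Conditions: MeI, THF, 25 °C; then aq. NaHCO3, CH2Cl2, 25 °C
Reagents that add atoms: none
Why: Quaternisation of the tertiary amine and E1cB (Hofmann-type) elimination with mild base, the standard unmasking of amine adducts of α-methylene lactones; C11 returns to sp2 and no other centre is affected.

Step 11
Reactants: 16 1β,10α-epoxy-8β,9α-dihydroxy-4αH-germacr-11(13)-en-12,6α-olide; 17 (E)-but-2-enoic anhydride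
Product: 18 8β,9α-bis[(E)-but-2-enoyloxy]-1β,10α-epoxy-4αH-germacr-11(13)-en-12,6α-olide
Conditions: DMAP (cat.), pyridine, CH2Cl2, 0 → 25 °C
Reagents that add atoms: 17 (E)-but-2-enoic anhydride, C/C=C/C(=O)OC(=O)/C=C/C
Why: DMAP-catalysed acyl transfer from the symmetric anhydride esterifies the two secondary hydroxyls, the only free hydroxyls present, under mild conditions that should not deconjugate the crotonyl groups or open the epoxide; no stereocentre changes.

Step 12
Reactants: 18 8β,9α-bis[(E)-but-2-enoyloxy]-1β,10α-epoxy-4αH-germacr-11(13)-en-12,6α-olide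
Product: 19 8β,9α-bis[(E)-but-2-enoyloxy]-1β,10β-dihydroxy-4αH-germacr-11(13)-en-12,6α-olide
Conditions: HClO4 (cat.), THF/H2O, 0 °C
Reagents that add atoms: water, O
Why: Acid-catalysed epoxide hydrolysis: water attacks the tertiary carbon C10 anti to the breaking C–O bond (borderline SN2, inversion), converting the 10α-oxygen of the epoxide into the 10β-hydroxyl with the C14 methyl α, while C1 keeps its β-oxygen; with C4=C5 saturated no transannular π-cyclisation can intervene.

Step 13
Reactants: 19 8β,9α-bis[(E)-but-2-enoyloxy]-1β,10β-dihydroxy-4αH-germacr-11(13)-en-12,6α-olide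
Product: 21 8β,9α-bis[(E)-but-2-enoyloxy]-10β-hydroxy-1-oxo-4αH-germacra-2Z,11(13)-dien-12,6α-olide, via ketol 20 (not isolated)
Conditions: IBX, 4-methoxypyridine N-oxide, DMSO, 25 → 45 °C
Reagents that add atoms: none
Why: IBX oxidises the single secondary alcohol to the ketone without glycol cleavage and then, as its N-oxide complex in excess, dehydrogenates the ketone (IBX ketone dehydrogenation) towards C2–C3, the only enolisable side because C10 is quaternary; the Z geometry is the less strained one for an enone in a ten-membered ring.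

Step 14
Reactants: 21 8β,9α-bis[(E)-but-2-enoyloxy]-10β-hydroxy-1-oxo-4αH-germacra-2Z,11(13)-dien-12,6α-olide
Product: 22 8β,9α-bis[(E)-but-2-enoyloxy]-2α,3α-epoxy-10β-hydroxy-1-oxo-4αH-germacr-11(13)-en-12,6α-olide (CNP0253228.1)
Conditions: t-BuOOH (decane), DBU (cat.), CH2Cl2, 0 °C
Reagents that add atoms: tert-butyl hydroperoxide, CC(C)(C)OO
Why: Weitz–Scheffer nucleophilic epoxidation: the tert-butylperoxy anion adds to C3 of the ketone-conjugated alkene, which is far more electrophilic than the ester-conjugated methylene lactone and crotonates, on the face anti to the neighbouring C4 β-methyl, and the enolate closes onto oxygen to give the ring-cis 2α,3α-epoxide.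

**Compound list**

1 | (2E,6E)-farnesol | CC(C)=CCC/C(C)=C/CC/C(C)=C/CO | starting material
2 | (2E,6E)-farnesyl chloride | CC(C)=CCC/C(C)=C/CC/C(C)=C/CCl | intermediate
3 | (2E,6E)-farnesyl diphosphate trisammonium salt | CC(C)=CCC/C(C)=C/CC/C(C)=C/COP(=O)([O-])OP(=O)([O-])[O-].[NH4+].[NH4+].[NH4+] | intermediate
4 | (R)-germacrene A | C=C(C)[C@H]1C/C=C(C)/CC/C=C(C)/CC1 | intermediate
5 | (7R)-germacra-1(10)E,4E,11(13)-trien-12-ol (not isolated) | C=C(CO)[C@H]1C/C=C(C)/CC/C=C(C)/CC1 | intermediate
6 | (7R)-germacra-1(10)E,4E,11(13)-trien-12-al (not isolated) | C=C(C=O)[C@H]1C/C=C(C)/CC/C=C(C)/CC1 | intermediate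
7 | germacrene A acid, (7R)-germacra-1(10)E,4E,11(13)-trien-12-oic acid | C=C(C(=O)O)[C@H]1C/C=C(C)/CC/C=C(C)/CC1 | intermediate
8 | 8β-hydroxygermacrene A acid (not isolated) | C=C(C(=O)O)[C@H]1C/C=C(C)/CC/C=C(C)/C[C@H]1O | intermediate
9 | 6α,8β-dihydroxygermacrene A acid (not isolated) | C=C(C(=O)O)[C@H]1[C@H](O)/C=C(C)/CC/C=C(C)/C[C@H]1O | intermediate
10 | eupatolide, 8β-hydroxygermacra-1(10)E,4E,11(13)-trien-12,6α-olide | C=C1C(=O)O[C@@H]2/C=C(\C)CC/C=C(\C)C[C@@H](O)[C@@H]12 | intermediate
11 | 9α-hydroxyeupatolide, 8β,9α-dihydroxygermacra-1(10)E,4E,11(13)-trien-12,6α-olide | C=C1C(=O)O[C@@H]2/C=C(\C)CC/C=C(\C)[C@H](O)[C@@H](O)[C@@H]12 | intermediate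
12 | 1β,10α-epoxy-8β,9α-dihydroxygermacra-4E,11(13)-dien-12,6α-olide | C=C1C(=O)O[C@@H]2/C=C(\C)CC[C@H]3O[C@]3(C)[C@H](O)[C@@H](O)[C@@H]12 | intermediate
13 | 13-(dimethylamino)-1β,10α-epoxy-8β,9α-dihydroxy-11βH-germacr-4E-en-12,6α-olide | CN(C)C[C@@H]1C(=O)O[C@@H]2/C=C(\C)CC[C@H]3O[C@]3(C)[C@H](O)[C@@H](O)[C@@H]12 | intermediate
14 | 13-(dimethylamino)-1β,10α-epoxy-8β,9α-dihydroxy-4αH,11βH-germacran-12,6α-olide | CN(C)C[C@@H]1C(=O)O[C@@H]2C[C@@H](C)CC[C@H]3O[C@]3(C)[C@H](O)[C@@H](O)[C@@H]12 | intermediate
15 | trimethylammonium iodide of 14 (not isolated) | C[N+](C)(C)C[C@@H]1C(=O)O[C@@H]2C[C@@H](C)CC[C@H]3O[C@]3(C)[C@H](O)[C@@H](O)[C@@H]12.[I-] | intermediate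
16 | 1β,10α-epoxy-8β,9α-dihydroxy-4αH-germacr-11(13)-en-12,6α-olide | C=C1C(=O)O[C@@H]2C[C@@H](C)CC[C@H]3O[C@]3(C)[C@H](O)[C@@H](O)[C@@H]12 | intermediate
17 | (E)-but-2-enoic anhydride | C/C=C/C(=O)OC(=O)/C=C/C | starting material
18 | 8β,9α-bis[(E)-but-2-enoyloxy]-1β,10α-epoxy-4αH-germacr-11(13)-en-12,6α-olide | C=C1C(=O)O[C@@H]2C[C@@H](C)CC[C@H]3O[C@]3(C)[C@H](OC(=O)/C=C/C)[C@@H](OC(=O)/C=C/C)[C@@H]12 | intermediate
19 | 8β,9α-bis[(E)-but-2-enoyloxy]-1β,10β-dihydroxy-4αH-germacr-11(13)-en-12,6α-olide | C=C1C(=O)O[C@@H]2C[C@@H](C)CC[C@@H](O)[C@@](C)(O)[C@H](OC(=O)/C=C/C)[C@@H](OC(=O)/C=C/C)[C@@H]12 | intermediate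
20 | 8β,9α-bis[(E)-but-2-enoyloxy]-10β-hydroxy-1-oxo-4αH-germacr-11(13)-en-12,6α-olide (ketol, not isolated) | C=C1C(=O)O[C@@H]2C[C@@H](C)CCC(=O)[C@@](C)(O)[C@H](OC(=O)/C=C/C)[C@@H](OC(=O)/C=C/C)[C@@H]12 | intermediate
21 | 8β,9α-bis[(E)-but-2-enoyloxy]-10β-hydroxy-1-oxo-4αH-germacra-2Z,11(13)-dien-12,6α-olide | C=C1C(=O)O[C@@H]2C[C@@H](C)/C=C\C(=O)[C@@](C)(O)[C@H](OC(=O)/C=C/C)[C@@H](OC(=O)/C=C/C)[C@@H]12 | intermediate
22 | 8β,9α-bis[(E)-but-2-enoyloxy]-2α,3α-epoxy-10β-hydroxy-1-oxo-4αH-germacr-11(13)-en-12,6α-olide (CNP0253228.1) | C=C1C(=O)O[C@@H]2C[C@@H](C)[C@@H]3O[C@@H]3C(=O)[C@@](C)(O)[C@H](OC(=O)/C=C/C)[C@@H](OC(=O)/C=C/C)[C@@H]12 | target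

**Step count and risks**

Total steps: 14. Longest linear sequence: 14 steps (1 → 22); 17 enters in step 11.

Steps most likely to fail:

1. Step 6. The enzyme may abstract the wrong hydrogen (9β or a C14 hydrogen) or epoxidise C1=C10, because regio- and face selectivity rest on a variant not evolved for this substrate. The fallback sets out from 10 and returns at 11. A variant with the 9β preference is used to give 9β-hydroxyeupatolide F1. Mitsunobu reaction of this cis-diol (HCO2H, PPh3, DIAD, THF, 0 °C) should esterify the more reactive allylic C9 hydroxyl with inversion to give 9α-formyloxy-8β-hydroxygermacra-1(10)E,4E,11(13)-trien-12,6α-olide F2. Brief treatment with KHCO3 in aqueous MeOH at 0 °C removes the formyl group and gives 11.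

2. Step 13. The hypervalent iodine reagent may cleave the C1–C10 bond of the α-ketol oxidatively, stall at the ketone, or give E/Z scrambling at the higher temperature. The fallback sets out from 19 and returns at 21. Swern oxidation ((COCl)2, DMSO, Et3N, CH2Cl2, −78 °C) gives ketol 20, now isolated. TMSOTf/Et3N in CH2Cl2 at 0 °C silylates the tertiary hydroxyl and the only possible enol to give the bis(trimethylsilyl) compound F3. Saegusa–Ito oxidation with Pd(OAc)2 in MeCN at 25 °C gives the 10-O-trimethylsilyl enone F4. HF·pyridine in THF at 0 °C frees the tertiary hydroxyl and gives 21.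

3. Step 14. Peroxide addition may show poor facial selectivity at C3, compete at the methylene lactone, or be accompanied by base-induced acyl migration. The fallback sets out from 21 and returns at 22. Luche reduction (NaBH4, CeCl3·7H2O, MeOH, −78 °C) should deliver hydride from the side of the C10 methyl in the cerium chelate and give the 1β-hydroxy-2Z-ene F5. Buffered mCPBA (NaHCO3, CH2Cl2, 0 °C) epoxidises this one electron-rich alkene, anti to the allylic hydroxyl as is usual for medium-ring cycloalkenols, and gives the 2α,3α-epoxy-1β-ol F6. Dess–Martin periodinane (NaHCO3, CH2Cl2, 25 °C) oxidises C1 and gives 22.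

Further compounds
F1 | step 6 | 9β-hydroxyeupatolide, 8β,9β-dihydroxygermacra-1(10)E,4E,11(13)-trien-12,6α-olide | C=C1C(=O)O[C@@H]2/C=C(\C)CC/C=C(\C)[C@@H](O)[C@@H](O)[C@@H]12
F2 | step 6 | 9α-formyloxy-8β-hydroxygermacra-1(10)E,4E,11(13)-trien-12,6α-olide | C=C1C(=O)O[C@@H]2/C=C(\C)CC/C=C(\C)[C@H](OC=O)[C@@H](O)[C@@H]12
F3 | step 13 | 8β,9α-bis[(E)-but-2-enoyloxy]-1,10β-bis(trimethylsilyloxy)-4αH-germacra-1,11(13)-dien-12,6α-olide | C=C1C(=O)O[C@@H]2C[C@@H](C)C/C=C(O[Si](C)(C)C)\[C@@](C)(O[Si](C)(C)C)[C@H](OC(=O)/C=C/C)[C@@H](OC(=O)/C=C/C)[C@@H]12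
F4 | step 13 | 8β,9α-bis[(E)-but-2-enoyloxy]-1-oxo-10β-(trimethylsilyloxy)-4αH-germacra-2Z,11(13)-dien-12,6α-olide | C=C1C(=O)O[C@@H]2C[C@@H](C)/C=C\C(=O)[C@@](C)(O[Si](C)(C)C)[C@H](OC(=O)/C=C/C)[C@@H](OC(=O)/C=C/C)[C@@H]12
F5 | step 14 | 8β,9α-bis[(E)-but-2-enoyloxy]-1β,10β-dihydroxy-4αH-germacra-2Z,11(13)-dien-12,6α-olide | C=C1C(=O)O[C@@H]2C[C@@H](C)/C=C\[C@@H](O)[C@@](C)(O)[C@H](OC(=O)/C=C/C)[C@@H](OC(=O)/C=C/C)[C@@H]12
F6 | step 14 | 8β,9α-bis[(E)-but-2-enoyloxy]-2α,3α-epoxy-1β,10β-dihydroxy-4αH-germacr-11(13)-en-12,6α-olide | C=C1C(=O)O[C@@H]2C[C@@H](C)[C@@H]3O[C@@H]3[C@@H](O)[C@@](C)(O)[C@H](OC(=O)/C=C/C)[C@@H](OC(=O)/C=C/C)[C@@H]12
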